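**Plan**
- Retrosynthesis: after removal of five benzyl ethers, the indane is cut at C3–C3a (the Friedel–Crafts bond) and the exocyclic alkene is read as a tautomerised quinone methide. Rejoining the benzylidene carbon to C3 gives a tetraarylcyclobutane, which is cut at its two guaiacyl–C(sp3) bonds and then across the ring ([2+2]) to a 3,5-dioxygenated cinnamic acid.
- Enabling feature: in the indane (C1 benzylidene-bearing carbon, C2 CH–resorcinyl, C3 CH–guaiacyl, C3a/C7a fusion, OH on C4 and C6) the exocyclic carbon and C3 are both 4-oxybenzylic, and C1–C2 links the two resorcinyl-bearing carbons. The skeleton is therefore a head-to-head tetraarylcyclobutane opened between its two guaiacyl-bearing carbons.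
- Forward: Doebner cinnamic acid → template-held head-to-head photodimer (the cyclobutane, the only ring made before the key step) → meso anhydride → hemiester → two decarboxylative arylations (benzyl-protected, then silyl-protected guaiacyl) → mono-phenol → oxidative ring opening with indane closure → global debenzylation.
- Stereochemistry: the photodimerisation fixes the cis (meso) relation of the resorcinyl rings. Quinidine-mediated methanolysis of the meso anhydride decides which carboxyl carbon later carries the free phenol, and so the absolute configuration of C2. C3 is set trans to the C2 aryl group in the ring closure, and the E alkene is the thermodynamic tautomer.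

Key step: step 13

Remark: quinidine is assumed to open the meso anhydride in the sense drawn (acid on the carbon that is arylated first), by analogy with unsubstituted cis-cycloalkane-1,2-dicarboxylic anhydrides; if the other hemiester formed, quinine would be used and nothing else would change.
Remark: after each arylation the new aryl group is drawn anti to the neighbouring resorcinyl ring; both guaiacyl-bearing carbons become trigonal in the key step, so any epimer at these two centres would converge on the same product.

**Step 1**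
Reactants: 1 3,5-bis(benzyloxy)benzaldehyde; 2 malonic acid
Product: 4 (2E)-3-[3,5-bis(benzyloxy)phenyl]prop-2-enoic acid, via arylidenemalonic acid 3 (not isolated)
Conditions: pyridine, piperidine (cat.), 100 °C
Reagents that add atoms: none
Why: Knoevenagel–Doebner condensation; the arylidenemalonic acid loses CO2 in hot pyridine and should give the E-cinnamic acid.

**Step 2**
Reactants: 4 (2 equiv); 5 naphthalene-1,8-diol
Product: 6 naphthalene-1,8-diyl bis{(2E)-3-[3,5-bis(benzyloxy)phenyl]prop-2-enoate}
Conditions: DCC, DMAP (cat.), CH2Cl2, 0 °C to rt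
Reagents that add atoms: none
Why: Steglich esterification of both peri hydroxyl groups, which places the two cinnamoyl units side by side on a rigid covalent template.

**Step 3**
Reactants: 6
Product: 7 naphthalene-1,8-diyl (1R,2S,3R,4S)-3,4-bis[3,5-bis(benzyloxy)phenyl]cyclobutane-1,2-dicarboxylate (meso, template-bound β-truxinate)
Conditions: hν (350–365 nm), crystalline solid, rt
Reagents that add atoms: none
Why: Template-directed [2+2] photocycloaddition: the peri-diester holds the two E double bonds parallel, head-to-head and within bonding distance, so suprafacial union on the syn faces should set all four stereocentres at once (esters cis, aryl groups cis, each ester trans to its neighbouring aryl group).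

**Step 4**
Reactants: 7
Product: 8 (1R,2S,3R,4S)-3,4-bis[3,5-bis(benzyloxy)phenyl]cyclobutane-1,2-dicarboxylic acid (meso); template 5 is recovered
Conditions: KOH, THF/H2O, rt; then aq. HCl
Reagents that add atoms: potassium hydroxide, [K+].[OH-]
Why: Saponification of two activated aryl esters; the carboxylates formed resist α-deprotonation, so the cyclobutane configuration should survive.

**Step 5**
Reactants: 8
Product: 9 cis-fused cyclic anhydride of 8 (6,7-diaryl-3-oxabicyclo[3.2.0]heptane-2,4-dione, meso)
Conditions: Ac2O, 80 °C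
Reagents that add atoms: none
Why: Cyclodehydration of a cis-1,2-dicarboxylic acid to the five-membered anhydride, which only the cis arrangement can form, so the meso configuration is kept.

**Step 6**
Reactants: 9
Product: 10 (1R,2S,3R,4S)-3,4-bis[3,5-bis(benzyloxy)phenyl]-2-(methoxycarbonyl)cyclobutane-1-carboxylic acid
Conditions: quinidine (1.1 equiv), MeOH (3 equiv), toluene, −55 °C; then aq. HCl wash
Reagents that add atoms: methanol, CO
Why: Alkaloid-mediated enantioselective alcoholysis (desymmetrisation) of a meso anhydride: quinidine acts as a chiral general base and directs methanol to one of the two enantiotopic carbonyl groups, which creates no new stereocentre but makes the existing four non-equivalent and sets the absolute configuration of the route.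

**Step 7**
Reactants: 11 4-bromo-2-methoxyphenol
Product: 12 1-(benzyloxy)-4-bromo-2-methoxybenzene
Conditions: BnBr, K2CO3, DMF, rt
Reagents that add atoms: benzyl bromide, BrCc1ccccc1
Why: Williamson ether synthesis; benzyl is chosen because it survives every later step and, on the oxygen para to the future cation, does not ionise off as an acetal protecting group would.

**Step 8**
Reactants: 10; 12
Product: 16 methyl (1R,2R,3R,4R)-2-[4-(benzyloxy)-3-methoxyphenyl]-3,4-bis[3,5-bis(benzyloxy)phenyl]cyclobutane-1-carboxylate, via N-acyloxyphthalimide 13 (not isolated), via arylmagnesium bromide 14 (not isolated), via arylzinc chloride 15 (not isolated)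
Conditions: 10, N-hydroxyphthalimide, DIC, DMAP (cat.), CH2Cl2, rt, then evaporate; 12, Mg, LiCl, THF, then ZnCl2; combine with NiCl2·glyme (20 mol %), 4,4′-di-tert-butyl-2,2′-bipyridine (40 mol %), THF/DMF, rt
Reagents that add atoms: none
Why: Nickel-catalysed decarboxylative (Negishi-type) arylation of a redox-active ester: electron transfer from low-valent nickel releases CO2 and a secondary cyclobutyl radical, which is captured by the aryl–nickel species and reductively eliminated, the aryl group entering anti to the neighbouring resorcinyl ring while the methyl ester and benzyl ethers are inert to the arylzinc reagent.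

**Step 9**
Reactants: 16
Product: 17 (1R,2R,3R,4R)-2-[4-(benzyloxy)-3-methoxyphenyl]-3,4-bis[3,5-bis(benzyloxy)phenyl]cyclobutane-1-carboxylic acid
Conditions: LiOH, THF/MeOH/H2O, 40 °C; then aq. HCl
Reagents that add atoms: lithium hydroxide, [Li+].[OH-]
Why: Ester saponification; benzyl ethers are stable to hydroxide, and any epimerisation α to the carboxylate is without consequence because that carbon becomes a radical centre in step 11.

**Step 10**
Reactants: 11
Product: 18 (4-bromo-2-methoxyphenoxy)tri(propan-2-yl)silane
Conditions: TIPSCl, imidazole, DMF, rt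
Reagents that add atoms: chlorotri(propan-2-yl)silane, CC(C)[Si](Cl)(C(C)C)C(C)C
Why: Silylation of the phenol; the bulky silyl ether survives organomagnesium and organozinc formation and can later be removed by fluoride without touching benzyl ethers.

**Step 11**
Reactants: 17; 18
Product: 22 {4-[(1R,2S,3R,4S)-2-[4-(benzyloxy)-3-methoxyphenyl]-3,4-bis[3,5-bis(benzyloxy)phenyl]cyclobutyl]-2-methoxyphenoxy}tri(propan-2-yl)silane, via N-acyloxyphthalimide 19 (not isolated), via arylmagnesium bromide 20 (not isolated), via arylzinc chloride 21 (not isolated)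
Conditions: 17, N-hydroxyphthalimide, DIC, DMAP (cat.), CH2Cl2, rt, then evaporate; 18, Mg, LiCl, THF, then ZnCl2; combine with NiCl2·glyme (20 mol %), 4,4′-di-tert-butyl-2,2′-bipyridine (40 mol %), THF/DMF, rt
Reagents that add atoms: none
Why: Second nickel-catalysed decarboxylative arylation of a redox-active ester, by the same radical capture and reductive elimination as in step 8; the aryl group should again enter anti to the adjacent resorcinyl ring, giving the cyclobutane with the two guaiacyl rings cis to each other and trans to the two cis resorcinyl rings.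

**Step 12**
Reactants: 22
Product: 23 4-{(1R,2S,3R,4S)-2-[4-(benzyloxy)-3-methoxyphenyl]-3,4-bis[3,5-bis(benzyloxy)phenyl]cyclobutyl}-2-methoxyphenol
Conditions: Bu4NF, AcOH, THF, 0 °C
Reagents that add atoms: none
Why: Fluoride-mediated cleavage of the aryl silyl ether, buffered so that the electron-rich phenoxide is never free; the benzyl ethers stay and the single phenol needed for step 13 is unveiled.

**Step 13**
Reactants: 23
Product: 26 4-{(E)-[(2S,3S)-4,6-bis(benzyloxy)-3-[4-(benzyloxy)-3-methoxyphenyl]-2-[3,5-bis(benzyloxy)phenyl]-2,3-dihydro-1H-inden-1-ylidene]methyl}-2-methoxyphenol (penta-O-benzylgnetulin), via ring-opened quinone methide cation 24 (not isolated), via indane quinone methide 25 (not isolated)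
Conditions: PhI(OAc)2 (1.0 equiv, slow addition), (CF3)2CHOH/CH2Cl2, −40 to 0 °C; then Et3N, rt
Reagents that add atoms: none
Why: Proposed new method: ligand exchange of the only free phenol on PhI(OAc)2 and loss of PhI and acetate give a phenoxonium ion, and the strained cyclobutane bond para-benzylic to it (between the two guaiacyl-bearing carbons) should break in a Grob-type heterolysis, because it lies parallel to the arene π system, its cleavage releases the ring strain, and it leaves a para-quinone methide on one carbon and a 4-benzyloxy-3-methoxybenzyl cation on the other (24). The closest known reaction types are oxidative Grob-type C–C fragmentations of para-hydroxybenzyl systems, the ring opening of 1,2-diarylcyclobutane radical cations and the Friedel–Crafts closure of bis(quinone methides) of 8–8′ stilbene dimers to indanes. The indane ring closes by intramolecular Friedel–Crafts alkylation, a 5-exo-trig attack (the cationic π system stays outside the new ring) of the resorcinol carbon ortho to the ring junction, activated ortho and para by the two benzyloxy groups, on the benzylic cation to give 25, and Et3N then moves the C1 hydrogen to oxygen so that the quinone methide becomes the E-benzylidene phenol, E because the aryl group avoids the peri C7–H. The new stereocentre C3 is controlled by the C2 stereocentre carried over unchanged from the cyclobutane, closure with the C2 and C3 aryl groups trans being preferred, and C2 is the resorcinyl-bearing carbon next to the cationic terminus, so the choice of which guaiacyl ring is free, made in step 6, decides the enantiomer. The selectivities needed are C–C cleavage over benzylic deprotonation or ortho trapping of the phenoxonium ion and cleavage toward the guaiacyl-bearing carbon over the resorcinyl-bearing one, secured by strain release and by the para-alkoxy group that stabilises only the former cation, and ring closure over loss of a proton or of the O-benzyl group from the cation, secured by the fast five-membered closure in non-nucleophilic solvent and by having benzyl, not an acetal, on that oxygen. The quinone methide terminus cannot act as a nucleophile, so no six-membered closure onto the other guaiacyl ring competes, and a second Friedel–Crafts closure to a bicyclo[3.3.0]octane is excluded because the cis (meso-type) relation of the resorcinyl rings would demand a trans ring fusion.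

**Step 14**
Reactants: 26
Product: 27 gnetulin, (1E,2S,3S)-2-(3,5-dihydroxyphenyl)-3-(4-hydroxy-3-methoxyphenyl)-1-[(4-hydroxy-3-methoxyphenyl)methylidene]-2,3-dihydro-1H-indene-4,6-diol
Conditions: BCl3, pentamethylbenzene, CH2Cl2, −78 °C; MeOH quench
Reagents that add atoms: none
Why: Lewis-acid debenzylation with a non-Lewis-basic cation scavenger: BCl3 activates each aryl benzyl ether and pentamethylbenzene captures the benzyl cations, so the stilbene double bond, the aryl methyl ethers and both stereocentres should be untouched at −78 °C.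

**Compound list**
1 | 3,5-bis(benzyloxy)benzaldehyde | O=Cc1cc(OCc2ccccc2)cc(OCc2ccccc2)c1 | starting material
2 | malonic acid | OC(=O)CC(=O)O | starting material
3 | 2-{[3,5-bis(benzyloxy)phenyl]methylidene}propanedioic acid (formed and consumed in situ) | OC(=O)C(=Cc1cc(OCc2ccccc2)cc(OCc2ccccc2)c1)C(=O)O | intermediate
4 | (2E)-3-[3,5-bis(benzyloxy)phenyl]prop-2-enoic acid | OC(=O)/C=C/c1cc(OCc2ccccc2)cc(OCc2ccccc2)c1 | intermediate
5 | naphthalene-1,8-diol | Oc1cccc2cccc(O)c12 | starting material
6 | naphthalene-1,8-diyl bis{(2E)-3-[3,5-bis(benzyloxy)phenyl]prop-2-enoate} | O=C(/C=C/c1cc(OCc2ccccc2)cc(OCc2ccccc2)c1)Oc1cccc2cccc(OC(=O)/C=C/c3cc(OCc4ccccc4)cc(OCc4ccccc4)c3)c12 | intermediate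
7 | naphthalene-1,8-diyl (1R,2S,3R,4S)-3,4-bis[3,5-bis(benzyloxy)phenyl]cyclobutane-1,2-dicarboxylate (meso; esters cis, aryl groups cis, the pairs trans) | O=C1Oc2cccc3cccc(OC(=O)[C@H]4[C@@H]1[C@H](c1cc(OCc5ccccc5)cc(OCc5ccccc5)c1)[C@@H]4c1cc(OCc4ccccc4)cc(OCc4ccccc4)c1)c23 | intermediate
8 | (1R,2S,3R,4S)-3,4-bis[3,5-bis(benzyloxy)phenyl]cyclobutane-1,2-dicarboxylic acid (meso) | OC(=O)[C@H]1[C@@H](C(=O)O)[C@H](c2cc(OCc3ccccc3)cc(OCc3ccccc3)c2)[C@@H]1c1cc(OCc2ccccc2)cc(OCc2ccccc2)c1 | intermediate
9 | 6,7-bis[3,5-bis(benzyloxy)phenyl]-3-oxabicyclo[3.2.0]heptane-2,4-dione (meso anhydride of 8; aryl groups cis to each other, trans to the anhydride ring) | O=C1OC(=O)[C@H]2[C@@H]1[C@H](c1cc(OCc3ccccc3)cc(OCc3ccccc3)c1)[C@@H]2c1cc(OCc2ccccc2)cc(OCc2ccccc2)c1 | intermediate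
10 | (1R,2S,3R,4S)-3,4-bis[3,5-bis(benzyloxy)phenyl]-2-(methoxycarbonyl)cyclobutane-1-carboxylic acid | OC(=O)[C@H]1[C@@H](C(=O)OC)[C@H](c2cc(OCc3ccccc3)cc(OCc3ccccc3)c2)[C@@H]1c1cc(OCc2ccccc2)cc(OCc2ccccc2)c1 | intermediate
11 | 4-bromo-2-methoxyphenol | COc1cc(Br)ccc1O | starting material
12 | 1-(benzyloxy)-4-bromo-2-methoxybenzene | COc1cc(Br)ccc1OCc1ccccc1 | intermediate
13 | 1,3-dioxoisoindolin-2-yl ester of 10 (formed and consumed in situ) | O=C(ON1C(=O)c2ccccc2C1=O)[C@H]1[C@@H](C(=O)OC)[C@H](c2cc(OCc3ccccc3)cc(OCc3ccccc3)c2)[C@@H]1c1cc(OCc2ccccc2)cc(OCc2ccccc2)c1 | intermediate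
14 | [4-(benzyloxy)-3-methoxyphenyl]magnesium bromide (formed and consumed in situ) | COc1cc([Mg]Br)ccc1OCc1ccccc1 | intermediate
15 | [4-(benzyloxy)-3-methoxyphenyl]zinc chloride (formed and consumed in situ) | COc1cc([Zn]Cl)ccc1OCc1ccccc1 | intermediate
16 | methyl (1R,2R,3R,4R)-2-[4-(benzyloxy)-3-methoxyphenyl]-3,4-bis[3,5-bis(benzyloxy)phenyl]cyclobutane-1-carboxylate (ester and guaiacyl ring cis, both trans to the two cis resorcinyl rings) | [C@H]1(c2ccc(OCc3ccccc3)c(OC)c2)[C@@H](C(=O)OC)[C@H](c2cc(OCc3ccccc3)cc(OCc3ccccc3)c2)[C@@H]1c1cc(OCc2ccccc2)cc(OCc2ccccc2)c1 | intermediate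
17 | (1R,2R,3R,4R)-2-[4-(benzyloxy)-3-methoxyphenyl]-3,4-bis[3,5-bis(benzyloxy)phenyl]cyclobutane-1-carboxylic acid | [C@H]1(c2ccc(OCc3ccccc3)c(OC)c2)[C@@H](C(=O)O)[C@H](c2cc(OCc3ccccc3)cc(OCc3ccccc3)c2)[C@@H]1c1cc(OCc2ccccc2)cc(OCc2ccccc2)c1 | intermediate
18 | (4-bromo-2-methoxyphenoxy)tri(propan-2-yl)silane | COc1cc(Br)ccc1O[Si](C(C)C)(C(C)C)C(C)C | intermediate
19 | 1,3-dioxoisoindolin-2-yl ester of 17 (formed and consumed in situ) | [C@H]1(c2ccc(OCc3ccccc3)c(OC)c2)[C@@H](C(=O)ON2C(=O)c3ccccc3C2=O)[C@H](c2cc(OCc3ccccc3)cc(OCc3ccccc3)c2)[C@@H]1c1cc(OCc2ccccc2)cc(OCc2ccccc2)c1 | intermediate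
20 | {3-methoxy-4-[tri(propan-2-yl)silyloxy]phenyl}magnesium bromide (formed and consumed in situ) | COc1cc([Mg]Br)ccc1O[Si](C(C)C)(C(C)C)C(C)C | intermediate
21 | {3-methoxy-4-[tri(propan-2-yl)silyloxy]phenyl}zinc chloride (formed and consumed in situ) | COc1cc([Zn]Cl)ccc1O[Si](C(C)C)(C(C)C)C(C)C | intermediate
22 | {4-[(1R,2S,3R,4S)-2-[4-(benzyloxy)-3-methoxyphenyl]-3,4-bis[3,5-bis(benzyloxy)phenyl]cyclobutyl]-2-methoxyphenoxy}tri(propan-2-yl)silane | [C@H]1(c2ccc(OCc3ccccc3)c(OC)c2)[C@@H](c2ccc(O[Si](C(C)C)(C(C)C)C(C)C)c(OC)c2)[C@H](c2cc(OCc3ccccc3)cc(OCc3ccccc3)c2)[C@@H]1c1cc(OCc2ccccc2)cc(OCc2ccccc2)c1 | intermediate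
23 | 4-{(1R,2S,3R,4S)-2-[4-(benzyloxy)-3-methoxyphenyl]-3,4-bis[3,5-bis(benzyloxy)phenyl]cyclobutyl}-2-methoxyphenol (guaiacyl rings cis, resorcinyl rings cis, the pairs trans) | [C@H]1(c2ccc(OCc3ccccc3)c(OC)c2)[C@@H](c2ccc(O)c(OC)c2)[C@H](c2cc(OCc3ccccc3)cc(OCc3ccccc3)c2)[C@@H]1c1cc(OCc2ccccc2)cc(OCc2ccccc2)c1 | intermediate
24 | ring-opened cation: 4-benzyloxy-3-methoxybenzylic cation with the para-quinone methide at the other end of the 2,3-diarylbutane chain (formed and consumed in situ) | O=C1C=CC(=C[C@H](c2cc(OCc3ccccc3)cc(OCc3ccccc3)c2)[C@H](c2cc(OCc3ccccc3)cc(OCc3ccccc3)c2)[CH+]c2ccc(OCc3ccccc3)c(OC)c2)C=C1OC | intermediate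
25 | 4-{[4,6-bis(benzyloxy)-3-[4-(benzyloxy)-3-methoxyphenyl]-2-[3,5-bis(benzyloxy)phenyl]-2,3-dihydro-1H-inden-1-yl]methylidene}-2-methoxycyclohexa-2,5-dien-1-one (2,3-trans, 1,2-trans; formed and consumed in situ) | O=C1C=CC(=C[C@@H]2c3cc(OCc4ccccc4)cc(OCc4ccccc4)c3[C@H](c3ccc(OCc4ccccc4)c(OC)c3)[C@H]2c2cc(OCc3ccccc3)cc(OCc3ccccc3)c2)C=C1OC | intermediate
26 | 4-{(E)-[(2S,3S)-4,6-bis(benzyloxy)-3-[4-(benzyloxy)-3-methoxyphenyl]-2-[3,5-bis(benzyloxy)phenyl]-2,3-dihydro-1H-inden-1-ylidene]methyl}-2-methoxyphenol | COc1cc(/C=C2/c3cc(OCc4ccccc4)cc(OCc4ccccc4)c3[C@H](c3ccc(OCc4ccccc4)c(OC)c3)[C@H]2c2cc(OCc3ccccc3)cc(OCc3ccccc3)c2)ccc1O | intermediate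
27 | gnetulin, (1E,2S,3S)-2-(3,5-dihydroxyphenyl)-3-(4-hydroxy-3-methoxyphenyl)-1-[(4-hydroxy-3-methoxyphenyl)methylidene]-2,3-dihydro-1H-indene-4,6-diol | COc1cc(/C=C2/c3cc(O)cc(O)c3[C@H](c3ccc(O)c(OC)c3)[C@H]2c2cc(O)cc(O)c2)ccc1O | target

Total step count: 14 (steps 7 and 10 prepare the two aryl bromides).
Longest linear sequence: 12 steps from 1 (steps 1–6, 8, 9, 11–14).

**Steps most likely to fail**

1. Step 13 (Proposed new method). The phenoxonium ion may lose its benzylic proton or be trapped at the methoxy-bearing ring carbon instead of fragmenting. The opened cation may shed a proton or its benzyl group before ring closure, which would erase the difference between the two ends and with it the enantiomeric purity. One-electron pathways may lead to cycloreversion into two stilbenes. The fallback leaves the cyclobutane route and uses the known biomimetic coupling of the monomeric stilbene, at the price of a late resolution. Setting out from 1, Wittig methylenation (Ph3PCH3Br, KOtBu, THF) would give 1,3-bis(benzyloxy)-5-ethenylbenzene F1. A Heck reaction with bromide 12 (Pd(OAc)2, P(o-tol)3, Et3N, DMF, 100 °C) would give (E)-tri-O-benzylisorhapontigenin F2, and BCl3/pentamethylbenzene would free isorhapontigenin F3. One-electron oxidation of F3 (FeCl3·6H2O, acetone/water) is expected to give, among regioisomeric dimers, the 8–8′ coupled bis(quinone methide), which closes and tautomerises to racemic gnetulin. Preparative HPLC on a chiral stationary phase would remove the antipode ent-gnetulin F4 and return the route at 27.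

2. Step 8 (step 11 shares the mechanism and the concern). Capture of the hindered secondary cyclobutyl radical by the dilute aryl–nickel species may be slow, so that β-scission of the ring to a benzylic radical, simple reduction, or acyl transfer from the active ester to the arylzinc reagent takes over. In the fallback the radical is used only to make a C–B bond and the aryl–cyclobutyl bond is formed in a two-electron cross-coupling. Setting out from 10, the active ester 13 would be isolated and submitted to copper-catalysed decarboxylative borylation (B2pin2, Cu(acac)2, LiOH·H2O, MgCl2, dioxane/DMF, rt), where a small and abundant boron partner traps the radical, to give the pinacol boronate methyl 3,4-bis[3,5-bis(benzyloxy)phenyl]-2-(4,4,5,5-tetramethyl-1,3,2-dioxaborolan-2-yl)cyclobutane-1-carboxylate F5. KHF2 (MeOH/H2O) would give the potassium trifluoroborate F6, and Suzuki–Miyaura coupling with 12 (Pd(OAc)2, di(1-adamantyl)-n-butylphosphine, Cs2CO3, toluene/H2O, 100 °C) returns the route at 16.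

3. Step 6. Discrimination between the two enantiotopic carbonyl groups of the hindered diaryl anhydride may be poor, giving hemiester of low enantiomeric purity that every later step would carry through. The fallback replaces reagent control by a classical resolution. Setting out from 9, unselective methanolysis (MeOH, Et3N, CH2Cl2) would give the racemic hemiester, that is 10 together with its antipode (1S,2R,3S,4R)-3,4-bis[3,5-bis(benzyloxy)phenyl]-2-(methoxycarbonyl)cyclobutane-1-carboxylic acid F7. Crystallisation with 1-phenylethylamine (one enantiomer, whichever precipitates 10) would give the less soluble diastereomeric salt, the 1-phenylethylammonium salt of 10 F8. Acidification returns the route at 10.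

**Further compounds**
F1 | step 13 | 1,3-bis(benzyloxy)-5-ethenylbenzene | C=Cc1cc(OCc2ccccc2)cc(OCc2ccccc2)c1
F2 | step 13 | (E)-tri-O-benzylisorhapontigenin, 1-(benzyloxy)-4-{(E)-2-[3,5-bis(benzyloxy)phenyl]ethenyl}-2-methoxybenzene | COc1cc(/C=C/c2cc(OCc3ccccc3)cc(OCc3ccccc3)c2)ccc1OCc1ccccc1
F3 | step 13 | isorhapontigenin, 5-[(E)-2-(4-hydroxy-3-methoxyphenyl)ethenyl]benzene-1,3-diol | COc1cc(/C=C/c2cc(O)cc(O)c2)ccc1O
F4 | step 13 | ent-gnetulin, (1E,2R,3R) antipode of 27 | COc1cc(/C=C2/c3cc(O)cc(O)c3[C@@H](c3ccc(O)c(OC)c3)[C@@H]2c2cc(O)cc(O)c2)ccc1O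
F5 | step 8 | methyl 3,4-bis[3,5-bis(benzyloxy)phenyl]-2-(4,4,5,5-tetramethyl-1,3,2-dioxaborolan-2-yl)cyclobutane-1-carboxylate (boron in place of the carboxyl group of 10, configuration retained) | CC1(C)OB([C@H]2[C@@H](C(=O)OC)[C@H](c3cc(OCc4ccccc4)cc(OCc4ccccc4)c3)[C@@H]2c2cc(OCc3ccccc3)cc(OCc3ccccc3)c2)OC1(C)C
F6 | step 8 | potassium trifluoroborate corresponding to F5 | [K+].F[B-](F)(F)[C@H]1[C@@H](C(=O)OC)[C@H](c2cc(OCc3ccccc3)cc(OCc3ccccc3)c2)[C@@H]1c1cc(OCc2ccccc2)cc(OCc2ccccc2)c1
F7 | step 6 | (1S,2R,3S,4R)-3,4-bis[3,5-bis(benzyloxy)phenyl]-2-(methoxycarbonyl)cyclobutane-1-carboxylic acid (antipode of 10) | OC(=O)[C@@H]1[C@H](C(=O)OC)[C@@H](c2cc(OCc3ccccc3)cc(OCc3ccccc3)c2)[C@H]1c1cc(OCc2ccccc2)cc(OCc2ccccc2)c1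
F8 | step 6 | 1-phenylethylammonium salt of 10 (amine stereochemistry not shown) | CC([NH3+])c1ccccc1.[O-]C(=O)[C@H]1[C@@H](C(=O)OC)[C@H](c2cc(OCc3ccccc3)cc(OCc3ccccc3)c2)[C@@H]1c1cc(OCc2ccccc2)cc(OCc2ccccc2)c1
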